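The numbers of this flask come from no measurement.

The ratio I wanted was between the second substrate's two ways out: a turn through the catalyst spends one partner, and a turn with itself spends none.

    2 second substrate → self-condensation product (k1 = 0.12 M⁻¹ s⁻¹)
    partner + catalyst intermediate A → free catalyst + target (k2 = 0.68 M⁻¹ s⁻¹)
    target ⇌ isomer of the product (K3 = 0.28, k3 = 0.0029 s⁻¹)
    second substrate + free catalyst ⇌ catalyst intermediate B (K4 = 2800 M⁻¹, k4 = 1.5 M⁻¹ s⁻¹)
    starting material + free catalyst ⇌ catalyst intermediate A (K5 = 6.9 M⁻¹, k5 = 1.6 M⁻¹ s⁻¹)
    partner + catalyst intermediate B → free catalyst + second product (k6 = 1.5 M⁻¹ s⁻¹)

| flask | starting material | second substrate | partner | free catalyst | time | remark |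
|---|---|---|---|---|---|---|
| south-west | 0.10 M (in portions, 5, over 1.5 h) | 0.0500 M | 0.105 M | 2.5 mM | 2.0 h | first portion at the start, last at 1.5 h |
| west | 0.10 M (fed, over 1.5 h) | 0.0500 M | 0.105 M | 2.5 mM | 2.0 h | all else is in the flask from the start; the feed brings no volume worth counting |
| south | 0.10 M | 0.0500 M (fed, over 1.5 h) | 0.105 M | 2.5 mM | 2.0 h | all else is in the flask from the start; the feed brings no volume worth counting |
| south-east | 0.10 M | 0.0500 M | 0.105 M | 2.5 mM | 2.0 h | everything together at the start |

- two of one species on the left: rate k times its square, two consumed each time
- run time (south-west): 2.0 h

- which flask leads in amount of target, in percent of the starting material charged ("all alike" within 1.5 percentage points) (south-west / west / south / south-east / all alike)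
- how much target is there at the end, in percent of the starting material charged: south-west
- how much target is there at the end, in percent of the starting material charged: west
- how much target is there at the end, in percent of the starting material charged: south
- how much target is there at the end, in percent of the starting material charged: south-east

I began with south-east. Let a be [second substrate] and a* the crossover level, the value of a at which catalyst and self-condensation consume it equally fast. With the whole catalyst free, a* was 0.0156 M. Summing the catalyst's share as a fell from its charge gave a* ln(1 + charge/a*), or 0.0224 M of second product. That sum assumes the catalyst stays the same throughout.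

Next I defined the target ceiling: the partner not spent on second product, times target's share of the target–isomer pair, over the starting material charged. That share is 78.1%, and the pair relaxes in 0.871 min, shorter than 2.0 h. I then worked with the fraction left. Call the partner not spent on second product R. With starting material and partner both near R, and intermediate A in quick balance, the rate constant for the pair was 0.0117 M⁻¹ s⁻¹, and the fraction left was one over one plus that constant times R times the time. This gave 56.4% of target.

The weak link was the free catalyst. Steady shares at the start put intermediate B at 0.476 and intermediate A at 0.528 of free catalyst, so free catalyst was 49.9% of the total, about half. Then a* fell to 0.00780 M, second product to 0.0156 M, the ceiling became 69.8%, and the fraction left was 11.7%. I left the constant for the pair at its whole-catalyst value, and south-east came to 61.7%.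

With starting material fed, I counted its time from mid-feed, leaving a fraction 17.5%: 57.6% in south-west and 57.6% in west. In south I put the fed second substrate near 0.00343 M, which made my second product 0.0347 M. I took south to its ceiling, 54.9%, giving 54.9%. My choice was south-east.

The forecast chose south-east, with 57%, 55%, 52% and 62% in the order of the flasks above, on the ground that “Charged all at once, the second substrate mostly self-condenses within minutes”. Its figure for south stood lower than my 54.9%.

The flasks gave 53.6%, 54.1%, 55.0% and 62.1%, in the same order, so south-east led. South-east had not come to rest at 2.00 h: partner stood at 8.07%, and at 20.0 h target read 68.7% and starting material 11.9%, with my ceiling at 69.8%. Against my ceiling of 54.9%, south, with partner, the limiting reagent, at 0%, read 55.0% of target at 2.00 h and 55.0% at 20.0 h.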